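Assumption: the sense of induction of the PyOX ligand is taken to parallel the known cyclic-enone case ((S)-ligand gives the (2R)-flavanone-type face), so the (R)-ligand is specified; if the sense is reversed, the (S)-ligand is used.

## Retrosynthetic overview

1. The target comes from its tris-MOM ether by a single global acetal cleavage.
2. The C2–aryl bond and both stereocentres (C2, C3) come from an enantioselective Pd(II)/PyOX conjugate arylation of a 3-(methoxymethoxy)chromone with an arylboronic acid.
3. The chromone comes from a 2-hydroxyaryl MOM-oxymethyl ketone by enaminone annulation. The ketone comes from resorcinol by two directed ortho-metalations (prenylation, then acylation with a glycolate Weinreb amide).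
4. The boronic acid comes from 4-bromophenol by ortho-iodination, Cu-catalysed prenylation and Br–Li exchange/borylation.
5. Ring order: the A and B benzene rings are bought; the pyranone C ring is closed before the coupling and is reduced to the chromanone during the coupling.

## Route

**Step 1**
Reactants: 1, resorcinol
Product: 2, 1,3-bis(methoxymethoxy)benzene
Conditions: NaH, MOMCl, DMF, 0 °C → rt
Reagents that add atoms: chloromethyl methyl ether (MOMCl), COCCl
Why: Double O-alkylation (MOM protection) of the phenoxides installs the ortho-directing groups needed for steps 2 and 5.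

**Step 2**
Reactants: 2, 1,3-bis(methoxymethoxy)benzene; 3, prenyl bromide (1-bromo-3-methylbut-2-ene)
Product: 4, 1,3-bis(methoxymethoxy)-2-(3-methylbut-2-en-1-yl)benzene
Conditions: n-BuLi, THF, 0 °C → rt; CuI (cat.), then 3, −78 °C → rt
Reagents that add atoms: none beyond reactant 3 (CC(C)=CCBr)
Why: Directed ortho-metalation occurs at C2, flanked by both OMOM groups, and the aryl metal is alkylated at the primary carbon of prenyl bromide (SN2) to give the linear prenyl group.

**Step 3**
Reactants: 5, methyl glycolate (methyl 2-hydroxyacetate)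
Product: 6, methyl 2-(methoxymethoxy)acetate
Conditions: MOMCl, i-Pr2NEt, CH2Cl2, 0 °C → rt
Reagents that add atoms: chloromethyl methyl ether, COCCl
Why: Standard MOM protection of a primary alcohol.

**Step 4**
Reactants: 6, methyl 2-(methoxymethoxy)acetate
Product: 7, N-methoxy-2-(methoxymethoxy)-N-methylacetamide
Conditions: MeNH(OMe)·HCl, i-PrMgCl, THF, −20 °C
Reagents that add atoms: N,O-dimethylhydroxylamine hydrochloride, CNOC.Cl
Why: Aminolysis of the ester by the magnesium amide gives the Weinreb amide.

**Step 5**
Reactants: 4, 1,3-bis(methoxymethoxy)-2-(3-methylbut-2-en-1-yl)benzene; 7, N-methoxy-2-(methoxymethoxy)-N-methylacetamide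
Product: 8, 1-[2,4-bis(methoxymethoxy)-3-(3-methylbut-2-en-1-yl)phenyl]-2-(methoxymethoxy)ethan-1-one
Conditions: n-BuLi, TMEDA, THF, 0 °C; then 7, −78 → 0 °C; aq. NH4Cl
Reagents that add atoms: none beyond reactant 7
Why: A second directed ortho-metalation (ortho to OMOM) followed by Weinreb ketone synthesis; the chelated tetrahedral intermediate prevents over-addition.

**Step 6**
Reactants: 8, the tris-MOM ketone
Product: 9, 1-[2-hydroxy-4-(methoxymethoxy)-3-(3-methylbut-2-en-1-yl)phenyl]-2-(methoxymethoxy)ethan-1-one
Conditions: HCl (1.25 M in MeOH, ca. 1.5 equiv), MeOH–CH2Cl2, 0 °C → rt, stopped at full conversion of 8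
Reagents that add atoms: none
Why: Chemoselective acetal solvolysis: the aryl MOM ortho to the carbonyl is twisted between acyl and prenyl and gives an H-bonded phenol, so it should cleave faster than the para aryl MOM and the alkyl MOM.

**Step 7**
Reactants: 9, the 2-hydroxyaryl ketone; 10, N,N-dimethylformamide dimethyl acetal
Product: 11, 3,7-bis(methoxymethoxy)-8-(3-methylbut-2-en-1-yl)-4H-chromen-4-one
Conditions: 10 (3 equiv), PhMe, 100 °C; then AcOH (cat.), 50 °C
Reagents that add atoms: none beyond reactant 10 (supplies C2 of the chromone)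
Why: Enaminone formation at the activated α-CH2, then intramolecular addition of the free phenol and loss of Me2NH, closes the pyranone ring (enaminone chromone annulation).

**Step 8**
Reactants: 12, 4-bromophenol
Product: 13, 4-bromo-2-iodophenol
Conditions: NIS (1.0 equiv), TsOH (cat.), MeCN, rt
Reagents that add atoms: N-iodosuccinimide, O=C1CCC(=O)N1I
Why: Electrophilic aromatic iodination; the para position is blocked, so substitution occurs ortho to OH.

**Step 9**
Reactants: 13, 4-bromo-2-iodophenol
Product: 14, 4-bromo-2-iodo-1-(methoxymethoxy)benzene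
Conditions: MOMCl, i-Pr2NEt, CH2Cl2, 0 °C → rt
Reagents that add atoms: chloromethyl methyl ether, COCCl
Why: Standard phenol MOM protection.

**Step 10**
Reactants: 14, 4-bromo-2-iodo-1-(methoxymethoxy)benzene; 3, prenyl bromide
Product: 15, 4-bromo-1-(methoxymethoxy)-2-(3-methylbut-2-en-1-yl)benzene
Conditions: i-PrMgCl·LiCl, THF, −30 °C; CuI (10 mol %), then 3, −30 °C → rt
Reagents that add atoms: none beyond reactant 3
Why: I/Mg exchange is much faster than Br/Mg exchange and is assisted by the ortho OMOM; Cu-catalysed allylic substitution then gives the linear prenyl arene.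

**Step 11**
Reactants: 15, 4-bromo-1-(methoxymethoxy)-2-(3-methylbut-2-en-1-yl)benzene
Product: 16, [4-(methoxymethoxy)-3-(3-methylbut-2-en-1-yl)phenyl]boronic acid
Conditions: n-BuLi, THF, −78 °C; B(Oi-Pr)3, −78 °C → rt; aq. NH4Cl
Reagents that add atoms: triisopropyl borate, CC(C)OB(OC(C)C)OC(C)C; water, O
Why: Br–Li exchange, borate trapping and mild hydrolysis give the boronic acid with the MOM ether and prenyl group intact.

**Step 12**
Reactants: 11, 3,7-bis(methoxymethoxy)-8-prenylchromone; 16, the arylboronic acid (2 equiv)
Product: 17, (2R,3R)-3,7-bis(methoxymethoxy)-2-[4-(methoxymethoxy)-3-(3-methylbut-2-en-1-yl)phenyl]-8-(3-methylbut-2-en-1-yl)chroman-4-one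
Conditions: Pd(OCOCF3)2 (10 mol %), (R)-t-BuPyOX (12 mol %), NH4PF6 (30 mol %), H2O (5 equiv), ClCH2CH2Cl, 60 °C
Reagents that add atoms: none (the C3 hydrogen comes from water)
Why: Proposed new method: Pd(II)/PyOX conjugate arylation with arylboronic acids is established for chromones and β-substituted cyclic enones but not for 3-oxygenated (α-alkoxy) chromones. Transmetalation gives a cationic (PyOX)Pd–aryl that binds C2=C3, and enantio-determining syn-carbopalladation puts the aryl on C2 (β to C=O, stabilised by O1) on the face set by the (R)-ligand, fixing C2 as R. The C3–Pd intermediate has no syn β-hydrogen, so it tautomerises to the O-bound enolate, which water protonates axially at C3 (anti to the axial C2–H) to give the diequatorial 2,3-trans (3R) α-alkoxy ketone, also the thermodynamic epimer. The closest known reaction is the Pd(TFA)2/t-BuPyOX asymmetric conjugate addition of arylboronic acids to chromones.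

**Step 13**
Reactants: 17, the tris-MOM dihydroflavonol
Product: 18, 3-hydroxyglabrol, (2R,3R)-3,7-dihydroxy-2-[4-hydroxy-3-(3-methylbut-2-en-1-yl)phenyl]-8-(3-methylbut-2-en-1-yl)chroman-4-one
Conditions: 3 M aq. HCl–MeOH (1:5), 45 °C, monitored and stopped at completion
Reagents that add atoms: none
Why: Acid-catalysed acetal solvolysis removes all three MOM ethers; the 2,3-trans diequatorial isomer is the thermodynamic one, so C3 is not eroded, and the mild temperature limits prenyl–phenol cyclisation.

## Compound list

1 | resorcinol | Oc1cccc(O)c1 | starting material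
2 | 1,3-bis(methoxymethoxy)benzene | COCOc1cccc(OCOC)c1 | intermediate
3 | prenyl bromide | CC(C)=CCBr | starting material
4 | 1,3-bis(methoxymethoxy)-2-(3-methylbut-2-en-1-yl)benzene | COCOc1cccc(OCOC)c1CC=C(C)C | intermediate
5 | methyl glycolate | COC(=O)CO | starting material
6 | methyl 2-(methoxymethoxy)acetate | COCOCC(=O)OC | intermediate
7 | N-methoxy-2-(methoxymethoxy)-N-methylacetamide | COCOCC(=O)N(C)OC | intermediate
8 | 1-[2,4-bis(methoxymethoxy)-3-(3-methylbut-2-en-1-yl)phenyl]-2-(methoxymethoxy)ethan-1-one | COCOCC(=O)c1ccc(OCOC)c(CC=C(C)C)c1OCOC | intermediate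
9 | 1-[2-hydroxy-4-(methoxymethoxy)-3-(3-methylbut-2-en-1-yl)phenyl]-2-(methoxymethoxy)ethan-1-one | COCOCC(=O)c1ccc(OCOC)c(CC=C(C)C)c1O | intermediate
10 | N,N-dimethylformamide dimethyl acetal | COC(OC)N(C)C | starting material
11 | 3,7-bis(methoxymethoxy)-8-(3-methylbut-2-en-1-yl)-4H-chromen-4-one | O=c1c(OCOC)coc2c(CC=C(C)C)c(OCOC)ccc12 | intermediate
12 | 4-bromophenol | Oc1ccc(Br)cc1 | starting material
13 | 4-bromo-2-iodophenol | Oc1ccc(Br)cc1I | intermediate
14 | 4-bromo-2-iodo-1-(methoxymethoxy)benzene | COCOc1ccc(Br)cc1I | intermediate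
15 | 4-bromo-1-(methoxymethoxy)-2-(3-methylbut-2-en-1-yl)benzene | COCOc1ccc(Br)cc1CC=C(C)C | intermediate
16 | [4-(methoxymethoxy)-3-(3-methylbut-2-en-1-yl)phenyl]boronic acid | COCOc1ccc(B(O)O)cc1CC=C(C)C | intermediate
17 | (2R,3R)-3,7-bis(methoxymethoxy)-2-[4-(methoxymethoxy)-3-(3-methylbut-2-en-1-yl)phenyl]-8-(3-methylbut-2-en-1-yl)chroman-4-one | CC(C)=CCc1cc([C@H]2Oc3c(ccc(OCOC)c3CC=C(C)C)C(=O)[C@@H]2OCOC)ccc1OCOC | intermediate
18 | 3-hydroxyglabrol | CC(C)=CCc1cc([C@H]2Oc3c(ccc(O)c3CC=C(C)C)C(=O)[C@@H]2O)ccc1O | target

## Summary

Total step count: 13.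
Longest linear sequence: 7 steps (1, 2, 5, 6, 7, 12, 13; the glycolate branch 3, 4, 5, 6, 7, 12, 13 is equally long).

Steps most likely to fail:

1. **Step 12 (the proposed new step).** The 3-alkoxy group may slow insertion, erode enantioselectivity, or give a cis/trans mixture at C3.
   Fallback (known chemistry): make 7-(methoxymethoxy)-8-prenylchromone from 4 with N-methoxy-N-methylacetamide by the same sequence. Run the established Pd(TFA)2/(R)-t-BuPyOX conjugate addition with 16 to give the (2S)-flavanone. Then install the 3-OH by Rubottom oxidation (TMSOTf/Et3N, then 1.0 equiv DMDO at −78 °C), which gives the 2,3-trans (2R,3R) product, and remove the MOM groups.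

2. **Step 6.** The mono-deprotection ortho to the ketone may over-cleave the second aryl MOM or the alkyl MOM.
   Fallback: skip the differentiation. Condense 8 with DMF-DMA, cyclise the enaminone with HCl/MeOH with loss of all MOM groups to 3,7-dihydroxy-8-prenylchromone, then re-install both MOM ethers (NaH, MOMCl) to reach 11.

3. **Step 13.** Acid may cyclise the ortho-prenyl phenols to chromans or cleave the secondary 3-OMOM too slowly.
   Fallback: change the protecting-group scheme to silyl ethers (7-O and 4'-O TBS, 3-O TES), swapped in after the lithiation steps on each fragment, so that the final unmasking uses buffered fluoride (HF·pyridine or TBAF/AcOH) instead of acid.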